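The G charged stays in the flask in one form or another, and in the grey run, this very flask followed so far, the readings of Q and E together come to nearly all of it, 99.0 %, at 8.00 d.

- grey: G 2 M; the very flask that is asked about, followed so far
- flask: G 2.0 M; time 15 d

- grey (time / d: Q / %, E / %): 0.625: 6, 14; 1.04: 14, 26; 2.00: 20, 60; 4.00: 23, 71; 8.00: 22, 77

(standard deviation of a reading: 2 percentage points)

- given per volume of solution although it is solid: G
- what may be going on: X -> E; Z -> E; Z -> L; X -> Q; Z <-> J; G <-> X; X <-> Z
- at the start none of G is in solution

- ratio of Q to E at 5.0 h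
- ratio of Q to E at 15 d
- which of Q and E there is more of at 15 d

Here is the quick number you asked for, reckoned from those readings in three steps.

1. Reading by reading, the ratio of Q to E goes 0.429, 0.538, 0.333, 0.324, 0.286, but a scatter of 2 percentage points weighs heavier on a Q of 6 % than on one of 22 %, so the single ratios are poor guides.

2. This reckoning therefore treats the ratio as one constant and pools the run: the sum of all Q readings over the sum of all E readings, 0.343, is the split, a selectivity read from the readings.

3. The split is the number offered for both 5.0 h and 15 d, so this estimate has E ahead and puts Q at 25.5 % of Q plus E.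

The forecast differs: it gives 0.55 at 5.0 h and 0.28 at 15 d, with E ahead, on the ground that “Q/E therefore starts high and falls”.

The flask gives 0.394 at 5.0 h and 0.357 at 15 d, a fall of 0.0370 against the 0.270 of the forecast, and E leads with 72.6 % against 26.0 % of Q.

    X → E (k = 0.0730 /h)
    Z → E (k = 0.0430 /h)
    Z → L (k = 0.00820 /h)
    X → Q (k = 0.0290 /h)
    Z ⇌ J (K = 1.00, k = 0.330 /h)
    G ⇌ X, rate k6*(cs6 - [X]) while solid is left; crystals form when [X] > cs6 (solubility = 1.30 M, k = 0.0490 /h)
    X ⇌ Z (K = 1.00, k = 0.0120 /h)

The neighbouring flask, charged with 0.50 M of G instead of 2.0 M with all else held, takes the same reckoning: a split of 0.343 puts Q at 25.5 % of Q plus E. That neighbour ends with 26.0 % of Q, 72.6 % of E and 1.39 % of L, each in percent of its own charge, which makes Q 26.4 % of Q plus E, and its ratio of Q to E stands at 0.394 at 5.0 h and 0.357 at 15 d.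

All runs come from a simulation for an exercise; scatter was added.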